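## Retrosynthetic overview

1. Halimane numbering is used: ring A = C1–C2–C3–C4–C5–C10 (C4 carries CH3 and CO2Me), ring B = C5–C6–C7–C8–C9–C10 (C8 carries CH3; C9 carries CH3 and the C11–C15 chain).
2. Last disconnections: Sharpless epoxidation of the C13=C14 allylic alcohol; B-alkyl Suzuki coupling that builds C11–C15 from a C9 vinyl group; one-position hydride shift C1=C2 → C1=C10.
3. Key disconnection: the Δ1(2)-octalin is an intramolecular Diels–Alder adduct in which C5–C10 and C3–C4 form together (diene C10=C1–C2=C3, dienophile the (Z)-C4=C5 α-methyl enoate, tether C6–C9).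
4. Enabling feature: in ring A the quaternary ester carbon C4 sits next to C5 and the ring alkene lies one allylic shift from C1=C2, so ring A is a cyclohexene retron (butadiene plus 2-methyl-2-enoate), while the four saturated carbons C6–C9 of ring B are the tether and already carry C8 and C9.
5. The acyclic triene comes from an enantioselective Ireland–Claisen rearrangement (C8–C9 bond, quaternary C9 with vinyl and ethynyl handles); rings A and B form together in step 8, the oxirane last in step 13.

Key step: step 8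

Assumption: the (R,R)-configured boron controller is taken to give the (2S,3S)-acid 6; the sense of induction is to be confirmed on the first run, and the (S,S)-controller would be used with no other change if it proved opposite.

## Route

Step 1
Reactants: 1 (2E)-3-methylpent-2-en-4-yn-1-ol; 2 propanoyl chloride
Product: 3 (2E)-3-methylpent-2-en-4-yn-1-yl propanoate
Conditions: Et3N, DMAP (cat.), CH2Cl2, 0 °C → rt
Reagents that add atoms: none
Why: DMAP-catalysed acylation of a primary allylic alcohol, which leaves the E alkene and the alkyne untouched.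

Step 2
Reactants: 3
Product: 6 (2S,3S)-3-ethynyl-2,3-dimethylpent-4-enoic acid, via boron ketene acetal 4 (not isolated), via acyloxyborane 5 (not isolated)
Conditions: (R,R)-2-bromo-4,5-diphenyl-1,3-bis{[3,5-bis(trifluoromethyl)phenyl]sulfonyl}-1,3,2-diazaborolidine (1.2 equiv), Et3N, toluene/hexane, −78 °C, then 4 °C; aqueous work-up
Reagents that add atoms: none
Why: Enantioselective Ireland–Claisen rearrangement of a chiral boron ketene acetal: Et3N in hydrocarbon solvent should give the ketene acetal with the C-methyl trans to O–B, the chair transition state (ethynyl equatorial, C9 methyl axial) converts the E alkene geometry into the required C8/C9 relative configuration, and the C2-symmetric controller selects the enantioface.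

Step 3
Reactants: 6
Product: 7 (2S,3S)-3-ethynyl-2,3-dimethylpent-4-en-1-ol
Conditions: LiAlH4, Et2O, 0 °C → rt; aqueous NaOH work-up
Reagents that add atoms: none
Why: Hydride reduction of the carboxylic acid to the primary alcohol, with the isolated alkene, the alkyne and both stereocentres unaffected.

Step 4
Reactants: 7
Product: 8 (3S,4S)-3-ethynyl-5-iodo-3,4-dimethylpent-1-ene
Conditions: I2, PPh3, imidazole, CH2Cl2, 0 °C → rt
Reagents that add atoms: iodine, II
Why: Appel-type iodination of a primary alcohol through the alkoxyphosphonium salt; no stereocentre is involved.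

Step 5
Reactants: 8; 9 bromoethene (vinyl bromide)
Product: 11 (3E,5R,6S)-5-ethenyl-7-iodo-5,6-dimethylhepta-1,3-diene, via alkenylzirconocene 10 (not isolated)
Conditions: Cp2Zr(H)Cl (1.1 equiv), THF, rt; then 9 (1 M in THF), Pd(PPh3)4 (5 mol %), rt
Reagents that add atoms: none
Why: Syn hydrozirconation of the terminal alkyne (zirconium on the terminal carbon; alkyne far faster than the vinyl group) followed by Negishi-type Pd-catalysed alkenyl–alkenyl coupling with retention should give the (E)-diene, the primary iodide being inert to both reagents at room temperature.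

Step 6
Reactants: 11; 12 N-tert-butylethanimine (acetaldehyde tert-butylimine)
Product: 14 (4R,5S,6E)-5-ethenyl-4,5-dimethylnona-6,8-dienal, via N-tert-butyl imine 13 (not isolated)
Conditions: 12, LiN(i-Pr)2, THF, 0 °C; then 11, DMPU, −78 °C → rt; then aqueous oxalic acid, rt
Reagents that add atoms: water, O
Why: Stork metalloenamine alkylation (SN2 of the lithium aza-enolate at the primary iodide) and imine hydrolysis give the two-carbon-homologated aldehyde without touching C8 or C9.

Step 7
Reactants: 14; 15 methyl 2-[bis(2,2,2-trifluoroethoxy)phosphoryl]propanoate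
Product: 16 methyl (2Z,6R,7S,8E)-7-ethenyl-2,6,7-trimethylundeca-2,8,10-trienoate
Conditions: 15, KN(SiMe3)2, 18-crown-6, THF, −78 °C
Reagents that add atoms: none
Why: Still–Gennari modification of the Horner–Wadsworth–Emmons reaction, whose kinetic control should place the ester cis to the chain (Z), the geometry that later sets C4 against C5.

Step 8
Reactants: 16
Product: 17 methyl (1S,4aR,5S,6R,8aR)-5-ethenyl-1,5,6-trimethyl-1,2,4a,5,6,7,8,8a-octahydronaphthalene-1-carboxylate
Conditions: MeAlCl2 (1.1 equiv), CH2Cl2, −78 °C → 0 °C; aqueous HCl quench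
Reagents that add atoms: none
Why: Concerted, Lewis-acid-accelerated normal-demand [4+2] cycloaddition of the 1,7,9-decatrienoate type (closest precedent: alkylaluminium-chloride-promoted intramolecular Diels–Alder reactions of terminally activated deca-2,7,9-trienoates), in which the C5–C10 bond closes ring B through a six-membered chair-like tether (C6–C9) and, together with the C3–C4 bond, closes ring A as the new cyclohexene. Suprafacial addition to the (Z)-enoate fixes the quaternary C4 against C5 (CO2Me cis to C6, CH3 cis to H5). The aluminium-bound ester should sit endo, which for a Z dienophile means the cis-fused transition state; of the chair tethers that allow cis fusion only the one with the C8 methyl equatorial, the C9 methyl axial and the diene arm axial is free of a 1,3-diaxial clash, and it places H5 on the face of the C9 methyl as the target requires. A trans-fused transition state on the same chair gives the same C5 configuration and the C10 stereocentre is erased in step 9, so the only selectivity needed is facial (C5 against C8/C9), and the two tether stereocentres secure it. The C9 vinyl group cannot reach the diene, the ester is the only Lewis-basic site, and the low temperature keeps the 1,2-dialkenylcyclohexane product away from any Cope pathway.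

Step 9
Reactants: 17
Product: 18 methyl (1S,5S,6R,8aR)-5-ethenyl-1,5,6-trimethyl-1,2,3,5,6,7,8,8a-octahydronaphthalene-1-carboxylate
Conditions: RuHCl(CO)(PPh3)3 (5 mol %), toluene, 80 °C
Reagents that add atoms: none
Why: Metal-hydride alkene isomerisation (reversible Ru–H addition and β-hydride elimination) should move the disubstituted C1=C2 alkene to the more stable trisubstituted C1=C10 position and stop there, because a further shift to C5=C10 would need a tertiary alkylruthenium at C10 beside the quaternary C9 and the C9 vinyl group has no allylic hydrogen; C10 is erased as a stereocentre and C5 is untouched.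

Step 10
Reactants: 19 ethyl 3-oxobutanoate
Product: 20 ethyl (2E)-3-{[(trifluoromethyl)sulfonyl]oxy}but-2-enoate
Conditions: Tf2O, aqueous Me4NOH, hexanes, 5–10 °C
Reagents that add atoms: trifluoromethanesulfonic anhydride, O=S(=O)(OS(=O)(=O)C(F)(F)F)C(F)(F)F
Why: O-sulfonylation of the β-keto ester enolate under biphasic conditions, where the non-chelating tetramethylammonium counter-ion should give the E enol triflate (triflate trans to the ester).

Step 11
Reactants: 20
Product: 21 (2E)-4-hydroxybut-2-en-2-yl trifluoromethanesulfonate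
Conditions: i-Bu2AlH (2.2 equiv), CH2Cl2, −78 °C
Reagents that add atoms: none
Why: 1,2-Reduction of the enoate to the allylic alcohol, with the alkenyl triflate inert at −78 °C and the alkene geometry retained.

Step 12
Reactants: 18; 21
Product: 23 methyl (1S,5S,6R,8aR)-5-[(3E)-5-hydroxy-3-methylpent-3-en-1-yl]-1,5,6-trimethyl-1,2,3,5,6,7,8,8a-octahydronaphthalene-1-carboxylate, via alkylborane 22 (not isolated)
Conditions: 9-borabicyclo[3.3.1]nonane dimer, THF, rt → 50 °C; then 21, Pd(dppf)Cl2 (5 mol %), aqueous K3PO4, DMF, rt → 50 °C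
Reagents that add atoms: none
Why: Anti-Markovnikov hydroboration of the only monosubstituted alkene followed by B-alkyl Suzuki–Miyaura coupling with the alkenyl triflate, which proceeds with retention and so delivers the (E)-trisubstituted allylic alcohol.

Step 13
Reactants: 23
Product: 24 methyl (1S,5S,6R,8aR)-5-{2-[(2R,3R)-3-(hydroxymethyl)-2-methyloxiran-2-yl]ethyl}-1,5,6-trimethyl-1,2,3,5,6,7,8,8a-octahydronaphthalene-1-carboxylate (CNP0324371.2)
Conditions: Ti(OiPr)4 (10 mol %), D-(−)-diethyl tartrate (12 mol %), t-BuOOH, 4 Å molecular sieves, CH2Cl2, −20 °C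
Reagents that add atoms: tert-butyl hydroperoxide, CC(C)(C)OO
Why: Sharpless asymmetric epoxidation, in which the D-tartrate catalyst delivers oxygen to the face of the (E)-allylic alcohol that gives the (2R,3R)-epoxy alcohol, while the ring alkene, lacking a directing hydroxyl, is left alone.

## Compound list

1 | (2E)-3-methylpent-2-en-4-yn-1-ol | OC/C=C(\C)C#C | starting material
2 | propanoyl chloride | CCC(=O)Cl | starting material
3 | (2E)-3-methylpent-2-en-4-yn-1-yl propanoate | CCC(=O)OC/C=C(\C)C#C | intermediate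
4 | boron ketene acetal of 3 on the (R,R)-diazaborolidine, C-methyl trans to O–B | C/C=C(/OB1N(S(=O)(=O)c2cc(C(F)(F)F)cc(C(F)(F)F)c2)[C@H](c2ccccc2)[C@@H](c2ccccc2)N1S(=O)(=O)c1cc(C(F)(F)F)cc(C(F)(F)F)c1)OC/C=C(\C)C#C | intermediate (not isolated)
5 | acyloxyborane: (R,R)-diazaborolidin-2-yl (2S,3S)-3-ethynyl-2,3-dimethylpent-4-enoate | O=C(OB1N(S(=O)(=O)c2cc(C(F)(F)F)cc(C(F)(F)F)c2)[C@H](c2ccccc2)[C@@H](c2ccccc2)N1S(=O)(=O)c1cc(C(F)(F)F)cc(C(F)(F)F)c1)[C@@H](C)[C@](C)(C=C)C#C | intermediate (not isolated)
6 | (2S,3S)-3-ethynyl-2,3-dimethylpent-4-enoic acid | OC(=O)[C@@H](C)[C@](C)(C=C)C#C | intermediate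
7 | (2S,3S)-3-ethynyl-2,3-dimethylpent-4-en-1-ol | OC[C@@H](C)[C@](C)(C=C)C#C | intermediate
8 | (3S,4S)-3-ethynyl-5-iodo-3,4-dimethylpent-1-ene | IC[C@@H](C)[C@](C)(C=C)C#C | intermediate
9 | bromoethene | C=CBr | starting material
10 | [(1E,3R,4S)-3-ethenyl-5-iodo-3,4-dimethylpent-1-en-1-yl]chloridobis(cyclopentadienyl)zirconium (cyclopentadienyl rings drawn σ-bound) | IC[C@@H](C)[C@](C)(C=C)/C=C/[Zr](Cl)(C1C=CC=C1)C1C=CC=C1 | intermediate (not isolated)
11 | (3E,5R,6S)-5-ethenyl-7-iodo-5,6-dimethylhepta-1,3-diene | IC[C@@H](C)[C@](C)(C=C)/C=C/C=C | intermediate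
12 | N-tert-butylethanimine | CC=NC(C)(C)C | starting material
13 | (4R,5S,6E)-N-tert-butyl-5-ethenyl-4,5-dimethylnona-6,8-dien-1-imine | CC(C)(C)N=CCC[C@@H](C)[C@](C)(C=C)/C=C/C=C | intermediate (not isolated)
14 | (4R,5S,6E)-5-ethenyl-4,5-dimethylnona-6,8-dienal | O=CCC[C@@H](C)[C@](C)(C=C)/C=C/C=C | intermediate
15 | methyl 2-[bis(2,2,2-trifluoroethoxy)phosphoryl]propanoate | COC(=O)C(C)P(=O)(OCC(F)(F)F)OCC(F)(F)F | starting material
16 | methyl (2Z,6R,7S,8E)-7-ethenyl-2,6,7-trimethylundeca-2,8,10-trienoate | COC(=O)/C(C)=C\CC[C@@H](C)[C@](C)(C=C)/C=C/C=C | intermediate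
17 | methyl (1S,4aR,5S,6R,8aR)-5-ethenyl-1,5,6-trimethyl-1,2,4a,5,6,7,8,8a-octahydronaphthalene-1-carboxylate (cis-fused) | COC(=O)[C@@]1(C)CC=C[C@@H]2[C@H]1CC[C@@H](C)[C@]2(C)C=C | intermediate
18 | methyl (1S,5S,6R,8aR)-5-ethenyl-1,5,6-trimethyl-1,2,3,5,6,7,8,8a-octahydronaphthalene-1-carboxylate | COC(=O)[C@@]1(C)CCC=C2[C@H]1CC[C@@H](C)[C@]2(C)C=C | intermediate
19 | ethyl 3-oxobutanoate | CCOC(=O)CC(C)=O | starting material
20 | ethyl (2E)-3-{[(trifluoromethyl)sulfonyl]oxy}but-2-enoate | C/C(OS(=O)(=O)C(F)(F)F)=C\C(=O)OCC | intermediate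
21 | (2E)-4-hydroxybut-2-en-2-yl trifluoromethanesulfonate | C/C(OS(=O)(=O)C(F)(F)F)=C\CO | intermediate
22 | B-alkyl-9-borabicyclo[3.3.1]nonane from 18 (boron on the terminal carbon of the former vinyl group) | COC(=O)[C@@]1(C)CCC=C2[C@H]1CC[C@@H](C)[C@]2(C)CCB1C2CCCC1CCC2 | intermediate (not isolated)
23 | methyl (1S,5S,6R,8aR)-5-[(3E)-5-hydroxy-3-methylpent-3-en-1-yl]-1,5,6-trimethyl-1,2,3,5,6,7,8,8a-octahydronaphthalene-1-carboxylate | COC(=O)[C@@]1(C)CCC=C2[C@H]1CC[C@@H](C)[C@]2(C)CC/C(C)=C/CO | intermediate
24 | methyl (1S,5S,6R,8aR)-5-{2-[(2R,3R)-3-(hydroxymethyl)-2-methyloxiran-2-yl]ethyl}-1,5,6-trimethyl-1,2,3,5,6,7,8,8a-octahydronaphthalene-1-carboxylate | COC(=O)[C@@]1(C)CCC=C2[C@H]1CC[C@@H](C)[C@]2(C)CC[C@@]1(C)O[C@@H]1CO | target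

## Step count and risks

Total step count: 13. Longest linear sequence: 11 (steps 1–9, 12, 13); steps 10 and 11 make the coupling partner 21.

Steps most likely to fail:

1. Step 9. The hydride walk may stop at an equilibrium that still holds the C1=C2 and C2=C3 isomers, or the catalyst may be held back by reversible insertion of the C9 vinyl group. The fallback sets out from 17 and comes back at 18. Dye-sensitised photo-oxygenation (O2, tetraphenylporphyrin, visible light, CH2Cl2, 0 °C; Schenck ene reaction) should remove the pseudo-axial ring-fusion hydrogen at C10 suprafacially and place oxygen on C2, giving methyl (1S,3S,5S,6R,8aR)-5-ethenyl-3-hydroperoxy-1,5,6-trimethyl-1,2,3,5,6,7,8,8a-octahydronaphthalene-1-carboxylate F1 with the alkene already at C1=C10. Reduction with PPh3 in the same flask gives the allylic alcohol methyl (1S,3S,5S,6R,8aR)-5-ethenyl-3-hydroxy-1,5,6-trimethyl-1,2,3,5,6,7,8,8a-octahydronaphthalene-1-carboxylate F2. Ionic deoxygenation (Et3SiH, BF3·OEt2, CH2Cl2, −40 °C) should then deliver hydride to the secondary C2 end of the allyl cation and give 18.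

2. Step 8. Cycloaddition of the trisubstituted (Z)-enoate may be slow enough for Lewis-acid-induced oligomerisation of the terminal diene to compete, and boat-like tethers may erode the facial selectivity. The fallback sets out from 16 and comes back at 17. Reduction with i-Bu2AlH (CH2Cl2, −78 °C) gives (2Z,6R,7S,8E)-7-ethenyl-2,6,7-trimethylundeca-2,8,10-trien-1-ol F3, and MnO2 (CH2Cl2, rt) gives (2Z,6R,7S,8E)-7-ethenyl-2,6,7-trimethylundeca-2,8,10-trienal F4. The much more reactive enal should cyclise at −78 °C with Me2AlCl through the same transition-state arrangement to (1S,4aR,5S,6R,8aR)-5-ethenyl-1,5,6-trimethyl-1,2,4a,5,6,7,8,8a-octahydronaphthalene-1-carbaldehyde F5. Pinnick oxidation (NaClO2, NaH2PO4, 2-methylbut-2-ene, t-BuOH/H2O) gives (1S,4aR,5S,6R,8aR)-5-ethenyl-1,5,6-trimethyl-1,2,4a,5,6,7,8,8a-octahydronaphthalene-1-carboxylic acid F6, and esterification with Me3SiCHN2 (MeOH/toluene) returns 17.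

3. Step 2. Enolisation of the conjugated enynyl ester may leak into the other ketene acetal geometry, enantioface discrimination by the boron controller may be incomplete, and the [3,3] shift to the quaternary carbon may be slow enough for the boron ketene acetal to decompose. The fallback sets out from 6 (of insufficient stereochemical purity) and comes back at 7. Steglich esterification with (R)-pantolactone (DCC, DMAP, CH2Cl2) gives (3R)-4,4-dimethyl-2-oxooxolan-3-yl (2S,3S)-3-ethynyl-2,3-dimethylpent-4-enoate F7 beside the diastereomeric ester of the mirror-image acid, (3R)-4,4-dimethyl-2-oxooxolan-3-yl (2R,3R)-3-ethynyl-2,3-dimethylpent-4-enoate F8. After separation by chromatography or crystallisation, LiAlH4 (Et2O, 0 °C) reduces F7 directly to 7, so enantiopurity then rests on a separable diastereomer and not on the controller.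

## Further compounds

F1 | step 9 | methyl (1S,3S,5S,6R,8aR)-5-ethenyl-3-hydroperoxy-1,5,6-trimethyl-1,2,3,5,6,7,8,8a-octahydronaphthalene-1-carboxylate | COC(=O)[C@@]1(C)C[C@H](OO)C=C2[C@H]1CC[C@@H](C)[C@]2(C)C=C
F2 | step 9 | methyl (1S,3S,5S,6R,8aR)-5-ethenyl-3-hydroxy-1,5,6-trimethyl-1,2,3,5,6,7,8,8a-octahydronaphthalene-1-carboxylate | COC(=O)[C@@]1(C)C[C@H](O)C=C2[C@H]1CC[C@@H](C)[C@]2(C)C=C
F3 | step 8 | (2Z,6R,7S,8E)-7-ethenyl-2,6,7-trimethylundeca-2,8,10-trien-1-ol | OC/C(C)=C\CC[C@@H](C)[C@](C)(C=C)/C=C/C=C
F4 | step 8 | (2Z,6R,7S,8E)-7-ethenyl-2,6,7-trimethylundeca-2,8,10-trienal | O=C/C(C)=C\CC[C@@H](C)[C@](C)(C=C)/C=C/C=C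
F5 | step 8 | (1S,4aR,5S,6R,8aR)-5-ethenyl-1,5,6-trimethyl-1,2,4a,5,6,7,8,8a-octahydronaphthalene-1-carbaldehyde | O=C[C@@]1(C)CC=C[C@@H]2[C@H]1CC[C@@H](C)[C@]2(C)C=C
F6 | step 8 | (1S,4aR,5S,6R,8aR)-5-ethenyl-1,5,6-trimethyl-1,2,4a,5,6,7,8,8a-octahydronaphthalene-1-carboxylic acid | OC(=O)[C@@]1(C)CC=C[C@@H]2[C@H]1CC[C@@H](C)[C@]2(C)C=C
F7 | step 2 | (3R)-4,4-dimethyl-2-oxooxolan-3-yl (2S,3S)-3-ethynyl-2,3-dimethylpent-4-enoate | O=C(O[C@H]1C(=O)OCC1(C)C)[C@@H](C)[C@](C)(C=C)C#C
F8 | step 2 | (3R)-4,4-dimethyl-2-oxooxolan-3-yl (2R,3R)-3-ethynyl-2,3-dimethylpent-4-enoate | O=C(O[C@H]1C(=O)OCC1(C)C)[C@H](C)[C@@](C)(C=C)C#C
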